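**Strategy.** Ring A is disconnected at C3–C4. Its C3 oxygen next to the quaternary C4 (C18 methyl, C19 hydroxymethyl) is read as a 2-formyl-2-methylcyclohexanone, the product of a ring contraction. In the key step a seven-membered α,β-epoxy ketone, in which C19 is still a ring atom between C3 and C4, rearranges under a Lewis acid: the C3 acyl carbon shifts from C19 to C4 with inversion, C19 leaves the ring as the axial formyl group, and ring A (C1–C5, C10) appears in its final size with C4 fixed. The precursor, a ring-A-homologated bicycle, is grown on (S)-carvone, whose isopropenyl group supplies C4, C18 and C19.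

Key step: step 13

Remark on the chemistry: locants are those of the labdane skeleton of the target (ring A = C1–C5 and C10; ring B = C5–C10; side chain C11–C16; C17 on C8; C18 and C19 on C4; C20 on C10); α denotes the face that carries C20, β the face of H5 and H9; compounds 1, 4 and 9 are taken as commercial.

Step 1
Reactants: 1 (S)-(+)-carvone
Product: 2 (5S)-6-methylcarvone (both C6 epimers)
Conditions: LiN(i-Pr)2, THF, −78 °C; MeI, −78 → 0 °C
Reagents that add atoms: iodomethane, CI
Why: Enolate alkylation: the cross-conjugated lithium enolate can form only at C6 (the later C10) and is methylated there (C20); the new centre need not be controlled because it becomes trigonal again in step 2.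

Step 2
Reactants: 2 (5S)-6-methylcarvone
Product: 3 6-allyl-6-methyl-(S)-carvone (allyl trans and methyl cis to the isopropenyl group)
Conditions: LiN(i-Pr)2, THF–DMPU, −78 °C; allyl bromide, −78 → 0 °C
Reagents that add atoms: allyl bromide, C=CCBr
Why: Second enolate alkylation: allyl bromide should add to the enolate face anti to the neighbouring isopropenyl group, which sets the quaternary C10 and brings in C1–C3.

Step 3
Reactants: 3 6-allyl-6-methyl-(S)-carvone; 4 2-(2-bromoethyl)-2-methyl-1,3-dioxolane
Product: 6 C9 methyl carbonate of the Grignard adduct (carbonate oxygen on the α face), via bromomagnesium C9 alkoxide 5 (not isolated)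
Conditions: 4, Mg, THF, rt; then 3, LaCl3·2LiCl (cat.), THF, −20 °C; then ClCO2Me, −20 °C → rt
Reagents that add atoms: methyl chloroformate, COC(=O)Cl
Why: Grignard 1,2-addition to the enone carbonyl should occur from the β face, anti to the axial C10 methyl group beside the carbonyl, so that the C9 oxygen lies on the α face; the alkoxide is acylated in the flask to the tertiary allylic carbonate needed in step 4.

Step 4
Reactants: 6 C9 methyl carbonate
Product: 8 ring-B methyl ketone (H9 β; C7=C8; C13 ketone), via dioxolane ketal 7 (not isolated)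
Conditions: Pd(OAc)2 (cat.), n-Bu3P, HCO2H, Et3N, dioxane, 80 °C; then 1 M HCl, THF, rt
Reagents that add atoms: water, O
Why: Palladium-catalysed formate hydrogenolysis of an allylic carbonate (Tsuji–Trost type): zerovalent palladium ionises the carbonate with inversion and the palladium hydride formed from formate should deliver hydrogen to the more substituted allyl terminus C9 on the β face, giving H9 β (side chain cis to C20) and the C7=C8 alkene; the acidic work-up hydrolyses the ketal.

Step 5
Reactants: 8 ring-B methyl ketone; 9 tert-butyl diethylphosphonoacetate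
Product: 10 tert-butyl (13E)-enoate (complete C11–C16 side chain; C10 allyl; C5 isopropenyl)
Conditions: NaH, THF, 0 °C → reflux
Reagents that add atoms: none
Why: Horner–Wadsworth–Emmons olefination of the methyl ketone should favour the E enoate (chain trans to the ester); any Z isomer would be removed by chromatography.

Step 6
Reactants: 10 tert-butyl (13E)-enoate
Product: 12 C3 primary alcohol, via C3 alkyldisiamylborane 11 (not isolated)
Conditions: bis(3-methylbutan-2-yl)borane (from BH3·SMe2 and 2-methylbut-2-ene), THF, 0 °C; then H2O2, NaOH, 0 °C → rt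
Reagents that add atoms: hydrogen peroxide, OO
Why: Hydroboration–oxidation: the hindered dialkylborane should add anti-Markovnikov only to the monosubstituted allyl double bond and leave the 1,1-disubstituted and trisubstituted alkenes and the ester.

Step 7
Reactants: 12 C3 primary alcohol
Product: 13 C3 aldehyde
Conditions: Dess–Martin periodinane, CH2Cl2, rt
Reagents that add atoms: none
Why: Dess–Martin oxidation converts the primary alcohol into the aldehyde under neutral conditions that spare the alkenes and the tert-butyl ester.

Step 8
Reactants: 13 C3 aldehyde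
Product: 14 A-homo alcohol (seven-membered ring C1–C2–C3(OH)–C19–C4(=C18H2)–C5–C10; C3 epimers)
Conditions: Me2AlCl, CH2Cl2, −78 → 0 °C
Reagents that add atoms: none
Why: Type 2 intramolecular carbonyl-ene reaction: the aluminium-bound aldehyde carbon C3 bonds to the terminal CH2 of the isopropenyl group (C19) with hydrogen transfer from its methyl group, closing the seven-membered ring; the C3 configuration is irrelevant because C3 is oxidised in step 9.

Step 9
Reactants: 14 A-homo alcohol
Product: 16 A-homo conjugated enone (C3 ketone; C19=C4; C18 methyl), via A-homo exo-methylene ketone 15 (not isolated)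
Conditions: Dess–Martin periodinane, CH2Cl2, rt; then DBU, rt
Reagents that add atoms: none
Why: Dess–Martin oxidation followed by base-mediated isomerisation of the β,γ-unsaturated ketone through its dienolate should give the conjugated trisubstituted enone and restore the C18 methyl group.

Step 10
Reactants: 16 A-homo conjugated enone
Product: 17 A-homo allylic alcohol (C3–OH α)
Conditions: (S)-Me-CBS oxazaborolidine (cat.), catecholborane, toluene, −78 °C
Reagents that add atoms: none
Why: Corey–Bakshi–Shibata reduction: with the alkenyl arm as the large group the (S)-catalyst should deliver hydride to the β face of the C3 carbonyl under catalyst control, giving the α alcohol.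

Step 11
Reactants: 17 A-homo allylic alcohol
Product: 18 A-homo epoxy alcohol (C19–C4 epoxide α; C3–OH α)
Conditions: VO(acac)2 (cat.), t-BuOOH, CH2Cl2, 0 °C → rt
Reagents that add atoms: tert-butyl hydroperoxide, CC(C)(C)OO
Why: Hydroxyl-directed vanadium-catalysed epoxidation of a cyclic allylic alcohol delivers oxygen syn to the C3 hydroxyl, i.e. to the more hindered α face of C19=C4 that an undirected reagent would avoid; the isolated and electron-poor alkenes should not react.

Step 12
Reactants: 18 A-homo epoxy alcohol
Product: 19 A-homo α,β-epoxy ketone (C3 ketone; C19–C4 epoxide α)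
Conditions: Dess–Martin periodinane, NaHCO3, CH2Cl2, rt
Reagents that add atoms: none
Why: Buffered Dess–Martin oxidation of the secondary alcohol gives the epoxy ketone without opening the epoxide.

Step 13
Reactants: 19 A-homo α,β-epoxy ketone
Product: 20 tert-butyl (13E)-3,19-dioxolabda-7,13-dien-15-oate (C19 formyl axial, cis to C20)
Conditions: BF3·OEt2, CH2Cl2, −78 → −20 °C
Reagents that add atoms: none
Why: BF3 binds the epoxide oxygen, the C4–O bond (tertiary, remote from the carbonyl) ionises, and in the same event the acyl carbon C3 migrates from C19 to C4 on the face opposite the departing oxygen, leaving C19 as an aldehyde carbon on C4. The closest known reaction type is the Lewis-acid 1,2-acyl shift (semipinacol-type rearrangement) of cyclic α,β-epoxy ketones with a β-alkyl group, which gives ring-contracted 2-formyl ketones. Ring A (C1, C2, C3, C4, C5, C10) is closed not by a cyclisation but by this suprafacial 1,2-shift, a ring contraction from seven to six members in which C19 is extruded. C4 is the only new stereocentre and is controlled by the epoxide configuration from step 11: migration with inversion at C4 places the formyl carbon C19 on the α face (axial, cis to C20) and leaves C18 equatorial. The step needs acyl migration to win over hydride migration from C19 (which would give the ring-retained 3,19-dione) and over loss of the formyl group; the high migratory aptitude of the acyl group toward the tertiary centre, the absence of an enolisable hydrogen between the two carbonyls and the low temperature should secure this, and the tert-butyl ester and both alkenes are expected to survive the brief exposure.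

Step 14
Reactants: 20 tert-butyl (13E)-3,19-dioxolabda-7,13-dien-15-oate
Product: 21 tert-butyl (13E)-3,19-dihydroxylabda-7,13-dien-15-oate (3-OH axial, β)
Conditions: LiBH(s-Bu)3 (L-Selectride), THF, −78 °C; aqueous work-up
Reagents that add atoms: none
Why: Bulky trialkylborohydride reduction: the aldehyde is reduced first and the C3 ketone, flanked by the quaternary C4, should then be attacked along the equatorial trajectory as in other 4,4-disubstituted 3-ketones, giving the axial β alcohol trans to C19.

Step 15
Reactants: 21 tert-butyl (13E)-3,19-dihydroxylabda-7,13-dien-15-oate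
Product: 22 19-O-tert-butyldimethylsilyl ether of 21
Conditions: TBSCl, imidazole, DMF, 0 °C → rt
Reagents that add atoms: tert-butyldimethylsilyl chloride, CC(C)(C)[Si](C)(C)Cl
Why: Silylation should take place only at the primary C19 hydroxyl, because the axial secondary C3 hydroxyl beside the quaternary C4 is far more hindered.

Step 16
Reactants: 22 19-O-tert-butyldimethylsilyl ether
Product: 23 3-O-acetate of 22
Conditions: Ac2O, DMAP, Et3N, CH2Cl2, rt → 40 °C
Reagents that add atoms: acetic anhydride, CC(=O)OC(C)=O
Why: DMAP-catalysed acylation acetylates the remaining hindered C3 hydroxyl with retention of configuration.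

Step 17
Reactants: 23 3-O-acetate
Product: 24 (13E)-3-acetoxy-19-hydroxylabda-7,13-dien-15-oic acid (target, CNP0129162.1)
Conditions: CF3CO2H, CH2Cl2, 0 °C; aqueous work-up
Reagents that add atoms: none
Why: Acidolysis should remove the tert-butyl ester (as 2-methylpropene) and the primary silyl ether in one operation while the acetate stays in place.

**Compound list**

1 | (S)-(+)-carvone | CC1=CC[C@@H](CC1=O)C(C)=C | starting material
2 | (5S)-6-methylcarvone (both C6 epimers) | CC1[C@H](CC=C(C)C1=O)C(C)=C | intermediate
3 | 6-allyl-6-methyl-(S)-carvone (allyl trans, methyl cis to isopropenyl) | C=CC[C@]1(C)[C@H](CC=C(C)C1=O)C(C)=C | intermediate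
4 | 2-(2-bromoethyl)-2-methyl-1,3-dioxolane | CC1(CCBr)OCCO1 | starting material
5 | bromomagnesium C9 alkoxide (not isolated; oxygen α, side chain β) | C=CC[C@]1(C)[C@H](CC=C(C)[C@]1([O-])CCC2(C)OCCO2)C(C)=C.[Mg+2].[Br-] | intermediate
6 | C9 methyl carbonate of the Grignard adduct (oxygen α) | C=CC[C@]1(C)[C@H](CC=C(C)[C@]1(OC(=O)OC)CCC2(C)OCCO2)C(C)=C | intermediate
7 | dioxolane ketal (not isolated; H9 β, C7=C8) | C=CC[C@]1(C)[C@H](CC=C(C)[C@H]1CCC2(C)OCCO2)C(C)=C | intermediate
8 | ring-B methyl ketone (H9 β, C7=C8, C13 ketone, C10 allyl and methyl, C5 isopropenyl) | C=CC[C@]1(C)[C@H](CC=C(C)[C@H]1CCC(C)=O)C(C)=C | intermediate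
9 | tert-butyl diethylphosphonoacetate | CCOP(=O)(CC(=O)OC(C)(C)C)OCC | starting material
10 | tert-butyl (13E)-enoate (C10 allyl, C5 isopropenyl) | C=CC[C@]1(C)[C@H](CC=C(C)[C@H]1CC/C(C)=C/C(=O)OC(C)(C)C)C(C)=C | intermediate
11 | C3 alkyldisiamylborane (not isolated) | CC(C)C(C)B(CCC[C@]1(C)[C@H](CC=C(C)[C@H]1CC/C(C)=C/C(=O)OC(C)(C)C)C(C)=C)C(C)C(C)C | intermediate
12 | C3 primary alcohol | OCCC[C@]1(C)[C@H](CC=C(C)[C@H]1CC/C(C)=C/C(=O)OC(C)(C)C)C(C)=C | intermediate
13 | C3 aldehyde | O=CCC[C@]1(C)[C@H](CC=C(C)[C@H]1CC/C(C)=C/C(=O)OC(C)(C)C)C(C)=C | intermediate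
14 | A-homo alcohol (C3–OH, C4=C18H2; C3 epimers) | OC1CC[C@]2(C)[C@H](CC=C(C)[C@H]2CC/C(C)=C/C(=O)OC(C)(C)C)C(=C)C1 | intermediate
15 | A-homo exo-methylene ketone (not isolated) | O=C1CC[C@]2(C)[C@H](CC=C(C)[C@H]2CC/C(C)=C/C(=O)OC(C)(C)C)C(=C)C1 | intermediate
16 | A-homo conjugated enone (C3 ketone, C19=C4) | O=C1CC[C@]2(C)[C@H](CC=C(C)[C@H]2CC/C(C)=C/C(=O)OC(C)(C)C)C(C)=C1 | intermediate
17 | A-homo allylic alcohol (C3–OH α) | O[C@@H]1CC[C@]2(C)[C@H](CC=C(C)[C@H]2CC/C(C)=C/C(=O)OC(C)(C)C)C(C)=C1 | intermediate
18 | A-homo epoxy alcohol (C19–C4 epoxide α, C3–OH α) | O[C@@H]1CC[C@]2(C)[C@H](CC=C(C)[C@H]2CC/C(C)=C/C(=O)OC(C)(C)C)[C@]3(C)O[C@@H]31 | intermediate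
19 | A-homo α,β-epoxy ketone (C3 ketone, C19–C4 epoxide α) | O=C1CC[C@]2(C)[C@H](CC=C(C)[C@H]2CC/C(C)=C/C(=O)OC(C)(C)C)[C@]3(C)O[C@@H]31 | intermediate
20 | tert-butyl (13E)-3,19-dioxolabda-7,13-dien-15-oate (C19 formyl axial, cis to C20) | O=C1CC[C@]2(C)[C@H](CC=C(C)[C@H]2CC/C(C)=C/C(=O)OC(C)(C)C)[C@]1(C)C=O | intermediate
21 | tert-butyl (13E)-3,19-dihydroxylabda-7,13-dien-15-oate (3-OH axial, β) | O[C@H]1CC[C@]2(C)[C@H](CC=C(C)[C@H]2CC/C(C)=C/C(=O)OC(C)(C)C)[C@]1(C)CO | intermediate
22 | 19-O-tert-butyldimethylsilyl ether of 21 | O[C@H]1CC[C@]2(C)[C@H](CC=C(C)[C@H]2CC/C(C)=C/C(=O)OC(C)(C)C)[C@]1(C)CO[Si](C)(C)C(C)(C)C | intermediate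
23 | 3-O-acetate of 22 | CC(=O)O[C@H]1CC[C@]2(C)[C@H](CC=C(C)[C@H]2CC/C(C)=C/C(=O)OC(C)(C)C)[C@]1(C)CO[Si](C)(C)C(C)(C)C | intermediate
24 | (13E)-3-acetoxy-19-hydroxylabda-7,13-dien-15-oic acid (3-OAc axial on the β face, C19 axial on the α face) | CC(=O)O[C@H]1CC[C@]2(C)[C@H](CC=C(C)[C@H]2CC/C(C)=C/C(=O)O)[C@]1(C)CO | target

Total step count: 17. Longest linear sequence: 17 steps, from (S)-carvone 1.

**Steps most likely to fail**

Step 13 (key step). The acyl shift may lose out to hydride migration from C19, which would give the ring-retained 3,19-dione, or the formyl ketone may lose its formyl group during the reaction or work-up. The fallback sets out from 18 and comes back at 20. The epoxy alcohol 18 would be silylated (TBSOTf, 2,6-lutidine) to the A-homo epoxy silyl ether F1. A bulky methylaluminium bis(aryloxide), MeAl(OAr)2 with Ar = 4-bromo-2,6-di-tert-butylphenyl (CH2Cl2, −78 °C), would then promote the known rearrangement of epoxy silyl ethers to β-siloxy aldehydes. Here the siloxy-bearing C3 would migrate from C19 to C4, with inversion at C4 and retention at C3, to give the ring-contracted 3-siloxy 19-aldehyde F2. HF·pyridine would free the 3-hydroxy 19-aldehyde F3, and Dess–Martin oxidation of its C3 hydroxyl would give 20.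

Step 8. The ene cyclisation may fail to close the seven-membered ring cleanly, through stepwise Prins pathways with unselective proton loss or through reaction of the aldehyde with the ring-B alkene. The fallback sets out from 13 and comes back at 16. Vinylmagnesium bromide (THF, −78 °C) would add to the aldehyde to give the vinyl carbinol F4 (both C3 epimers), and Dess–Martin oxidation would give the vinyl ketone F5. Ring-closing metathesis of F5 with the isopropenyl group (second-generation Grubbs catalyst, toluene, 80 °C) would close the seven-membered enone 16 directly.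

Step 4. Hydride may be delivered to C7 instead of C9, the allylpalladium intermediate may eliminate to a diene, or the facial course of step 3 may place H9 on the wrong face. The fallback sets out from 3 and comes back at 7, which the acidic work-up of step 4 converts into 8. The Grignard reagent from 4 would be added to 3 as in step 3, but the adduct would be isolated as the tertiary allylic alcohol F6. Oxidative 1,3-transposition with IBX in DMSO would give the transposed enone F7 (C7 ketone, C8=C9). Luche reduction (NaBH4, CeCl3·7H2O, MeOH) should give the C7 allylic alcohol F8 with the hydroxyl on the α face, cis to the isopropenyl group, as in the reduction of carvone to cis-carveol. Mitsunobu displacement with 2-nitrobenzenesulfonylhydrazide (PPh3, diethyl azodicarboxylate, THF, −30 °C → rt) would form the allylic diazene with inversion at C7. Its loss of N2 transfers hydrogen to C9 on the β face and moves the alkene to C7=C8, giving 7 independently of the facial course of the Grignard addition.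

Further compounds
F1 | step 13 | A-homo epoxy silyl ether (3-O-tert-butyldimethylsilyl ether of 18) | CC(C)(C)[Si](C)(C)O[C@@H]1CC[C@]2(C)[C@H](CC=C(C)[C@H]2CC/C(C)=C/C(=O)OC(C)(C)C)[C@]3(C)O[C@@H]31
F2 | step 13 | ring-contracted 3-siloxy 19-aldehyde (3-O-silyl α, C19 formyl α) | CC(C)(C)[Si](C)(C)O[C@@H]1CC[C@]2(C)[C@H](CC=C(C)[C@H]2CC/C(C)=C/C(=O)OC(C)(C)C)[C@]1(C)C=O
F3 | step 13 | ring-contracted 3-hydroxy 19-aldehyde (3-OH α) | O[C@@H]1CC[C@]2(C)[C@H](CC=C(C)[C@H]2CC/C(C)=C/C(=O)OC(C)(C)C)[C@]1(C)C=O
F4 | step 8 | vinyl carbinol (C3 epimers) | C=CC(O)CC[C@]1(C)[C@H](CC=C(C)[C@H]1CC/C(C)=C/C(=O)OC(C)(C)C)C(C)=C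
F5 | step 8 | vinyl ketone | C=CC(=O)CC[C@]1(C)[C@H](CC=C(C)[C@H]1CC/C(C)=C/C(=O)OC(C)(C)C)C(C)=C
F6 | step 4 | tertiary allylic alcohol (C9–OH α) | C=CC[C@]1(C)[C@H](CC=C(C)[C@]1(O)CCC2(C)OCCO2)C(C)=C
F7 | step 4 | transposed enone (C7 ketone, C8=C9) | C=CC[C@]1(C)[C@H](CC(=O)C(C)=C1CCC2(C)OCCO2)C(C)=C
F8 | step 4 | C7 allylic alcohol (C7–OH α) | C=CC[C@]1(C)[C@H](C[C@@H](O)C(C)=C1CCC2(C)OCCO2)C(C)=C
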